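## Retrosynthetic overview

1. Target 16 ⇐ hydrolysis of the C2 methyl enol ether and the catechol silylene of tricycle 15.
2. 15 ⇐ one-flask double cationic cyclization of the monocyclic dearomatized acylphloroglucinol 13. Ring B closes first (C1–C8, PPAP-type), then the cycloheptane (C11–C12, ene-type cation–olefin closure ending in the isopropenyl group).
3. 13 ⇐ dearomative Claisen shift of a 2-methylallyl group from O4 to C5 of phenol 11.
4. 11 ⇐ C1-prenylation and O9-methylation of 9; 9 ⇐ three-component ortho-quinone methide coupling of benzophenone 4, (R)-lavandulal 6 and a 4-methylpent-3-enyl Grignard reagent.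
5. 4 ⇐ Hoesch acylation of 5-methoxyresorcinol. Ring order: ring A is bought as the arene; ring B and the seven-membered ring are the last C–C bonds made.

Assumption: (R)-(−)-lavandulol is taken as a purchasable natural terpene alcohol (otherwise from the cheap racemate by lipase resolution), and the enol tautomer drawn in the target SMILES is treated as equivalent to its fast-exchanging tautomers.

Locants: C1–C9 are those of the bicyclo[3.3.1]nonane core (C1 bridgehead with prenyl, C3 aroyl carbon, C5 other bridgehead, C6, C7, C8 = CMe2, C9 bridging C=O). C10–C14 are the extra cycloheptane carbons from C5 to C6 (C11 = CMe2, C12 = CH-isopropenyl). O4 and O9 are the oxygens on C4 and C9. The same locants are used for the corresponding atoms of all earlier intermediates.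

## Route

Step 1
Reactants: 1 5-methoxyresorcinol; 2 3,4-dihydroxybenzonitrile
Product: 3 (3,4-dihydroxyphenyl)(2,4-dihydroxy-6-methoxyphenyl)methanone
Conditions: ZnCl2, HCl (g), Et2O, 0 °C; then H2O, 100 °C
Reagents that add atoms: water, O
Why: Houben–Hoesch acylation: the nitrilium ion attacks the ring position para to one hydroxyl and ortho to the other, and ketimine hydrolysis gives the 2,4-dihydroxy-6-methoxy ketone, whose single ortho-methoxy group (O2) later distinguishes C1 from C5 (the minor 2,6-dihydroxy-4-methoxy isomer is removed by crystallisation).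

Step 2
Reactants: 3 (3,4-dihydroxyphenyl)(2,4-dihydroxy-6-methoxyphenyl)methanone
Product: 4 (2,2-di-tert-butyl-1,3,2-benzodioxasilol-5-yl)(2,4-dihydroxy-6-methoxyphenyl)methanone
Conditions: tBu2Si(OTf)2, 2,6-lutidine, DMF, 0 °C
Reagents that add atoms: di-tert-butylsilyl bis(trifluoromethanesulfonate), CC(C)(C)[Si](OS(=O)(=O)C(F)(F)F)(OS(=O)(=O)C(F)(F)F)C(C)(C)C
Why: Silylene protection of a 1,2-diol: only the vicinal catechol hydroxyls can close the five-membered dioxasilole, so O4–H and O9–H stay free.

Step 3
Reactants: 5 (R)-lavandulol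
Product: 6 (R)-lavandulal
Conditions: Dess–Martin periodinane, CH2Cl2, 0 °C; used at once
Reagents that add atoms: none
Why: Dess–Martin oxidation under non-basic conditions at low temperature keeps the epimerisable α-stereocentre (the future C7, taken from the chiral pool) and the β,γ-alkene in place.

Step 4
Reactants: 4 (2,2-di-tert-butyl-1,3,2-benzodioxasilol-5-yl)(2,4-dihydroxy-6-methoxyphenyl)methanone; 6 (R)-lavandulal
Product: 9 C5-(6S,7S)-alkylated dihydroxy-methoxy benzophenone, via benzylic magnesium alkoxide adduct 7 (not isolated), via ortho-quinone methide 8 (not isolated)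
Conditions: EtMgBr (2.1 equiv), PhMe, 0 °C; 6, rt; then 4-methylpent-3-enylmagnesium bromide (2 equiv), CuBr·SMe2 (10 mol%), −20 to 40 °C; aq. NH4Cl
Reagents that add atoms: 4-methylpent-3-enylmagnesium bromide (made from commercial 5-bromo-2-methylpent-2-ene and Mg), CC(C)=CCC[Mg]Br
Why: Proposed new method: the bis(bromomagnesium) phenoxide delivers the aldehyde to C5, the carbon between the two oxido groups (magnesium-phenoxide ortho-hydroxyalkylation); the benzylic alkoxide 7 then loses magnesium oxide-hydroxide to give ortho-quinone methide 8, which takes up the copper-assisted Grignard reagent in a 1,4-addition while the doubly ortho-substituted diaryl ketone is too hindered to be attacked; C6 is set by a Felkin–Anh/allylic-strain model (C7–H eclipses the exocyclic C5=C6 bond and the nucleophile enters anti to the isopropenyl group, giving 6S); the closest known reaction type is Grignard addition to ortho-quinone methides generated from ortho-hydroxybenzyl alkoxides.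

Step 5
Reactants: 9 C5-(6S,7S)-alkylated dihydroxy-methoxy benzophenone
Product: 10 C1-prenylated phenol
Conditions: NaH (1.0 equiv), prenyl bromide, PhMe, 0 °C to rt
Reagents that add atoms: prenyl bromide (1-bromo-3-methylbut-2-ene), CC(C)=CCBr
Why: ortho-C-allylation of a sodium phenoxide in a non-polar solvent: one equivalent of base deprotonates only the non-chelated O9–H, and its single free ortho carbon is C1.

Step 6
Reactants: 10 C1-prenylated phenol
Product: 11 O9-methyl ether
Conditions: MeI, K2CO3, acetone, reflux
Reagents that add atoms: iodomethane, CI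
Why: Williamson etherification selective for the non-chelated hydroxyl (O4–H stays hydrogen-bonded to the ketone); this leaves O4 as the only site for the next allylation and stores C9 as an enol ether for step 8.

Step 7
Reactants: 11 O9-methyl ether
Product: 13 dearomatized C5-quaternary dienone, via aryl 2-methylallyl ether 12 (not isolated)
Conditions: KOtBu, methallyl bromide, THF, 0 °C to rt; then PhMe, 130 °C (sealed tube)
Reagents that add atoms: methallyl bromide (3-bromo-2-methylprop-1-ene), CC(=C)CBr
Why: Williamson O-allylation followed by a dearomative aromatic Claisen rearrangement: the [3,3] shift from O4 can only reach C5 (the other ortho carbon carries the acyl group), and in the chair transition state C6 turns its hydrogen toward O4 and its bulky C7 branch away from the migrating allyl unit, so the 2-methylallyl group enters on the face of the smaller 4-methylpent-3-enyl chain and sets quaternary C5 as drawn.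

Step 8
Reactants: 13 dearomatized C5-quaternary dienone
Product: 15 tricyclic C2 methyl enol ether, via ring B-closed bicyclic dione 14 (not isolated)
Conditions: HCO2H, CH2Cl2, 0 °C to rt
Reagents that add atoms: none
Why: Proposed new method: formic acid protonates the two 1,1-disubstituted alkenes; the C8 tertiary cation is captured by the enol ether carbon C1 on the ring face fixed by C5 (the known formic acid cationic cyclization of isopropenyl-bearing dearomatized acylphloroglucinols to type B PPAP cores), and the resulting C9 oxocarbenium ion gives up its methyl group to formate, which is the irreversible exit that O-cyclized oxocarbenium ions lack; the C11 cation from the 2-methylallyl group is then attacked 7-exo by the trisubstituted alkene on C6 through a chair-like transition state with the developing isopropyl cation pseudo-equatorial and anti to C7, and loss of a methyl proton gives the isopropenyl group and C12 (S); the closest known type for this second closure is the ene-type cation–olefin cyclization of terpenes that ends in an isopropenyl group.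

Step 9
Reactants: 15 tricyclic C2 methyl enol ether
Product: 16 target CNP0140614.2
Conditions: LiOH, dioxane/H2O (degassed), 90 °C; then aq. HCl to pH 3
Reagents that add atoms: water, O
Why: Hydroxide cleaves the vinylogous methyl ester by addition–elimination at C2 (a known last step for O-methyl PPAPs) and the aryl silyl ethers at silicon; no stereocentre can epimerise because both bridgeheads are quaternary.

## Compound list

1 | 5-methoxyresorcinol (5-methoxybenzene-1,3-diol) | COc1cc(O)cc(O)c1 | starting material
2 | 3,4-dihydroxybenzonitrile | N#Cc1ccc(O)c(O)c1 | starting material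
3 | (3,4-dihydroxyphenyl)(2,4-dihydroxy-6-methoxyphenyl)methanone | COc1cc(O)cc(O)c1C(=O)c1ccc(O)c(O)c1 | intermediate
4 | (2,2-di-tert-butyl-1,3,2-benzodioxasilol-5-yl)(2,4-dihydroxy-6-methoxyphenyl)methanone | COc1cc(O)cc(O)c1C(=O)c1ccc2O[Si](C(C)(C)C)(C(C)(C)C)Oc2c1 | intermediate
5 | (R)-lavandulol, (2R)-5-methyl-2-(prop-1-en-2-yl)hex-4-en-1-ol | OC[C@H](CC=C(C)C)C(C)=C | starting material
6 | (R)-lavandulal, (2R)-5-methyl-2-(prop-1-en-2-yl)hex-4-enal | O=C[C@H](CC=C(C)C)C(C)=C | intermediate
7 | hydroxyalkylation adduct: 4 carrying at C5 a (2R)-1-hydroxy-5-methyl-2-(prop-1-en-2-yl)hex-4-enyl group (carbinol epimers; magnesium salt in the flask) | COc1cc(O)c(C(O)[C@H](CC=C(C)C)C(C)=C)c(O)c1C(=O)c1ccc2O[Si](C(C)(C)C)(C(C)(C)C)Oc2c1 | intermediate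
8 | ortho-quinone methide: C9 keto, C5=C6 exocyclic alkylidene carrying the (S)-configured C7 with prenyl and isopropenyl (alkene geometry not fixed) | COC1=CC(=O)C(=C[C@H](CC=C(C)C)C(C)=C)C(O)=C1C(=O)c1ccc2O[Si](C(C)(C)C)(C(C)(C)C)Oc2c1 | intermediate
9 | (2,2-di-tert-butyl-1,3,2-benzodioxasilol-5-yl){3-[(6S,7S)-2,10-dimethyl-7-(prop-1-en-2-yl)undeca-2,9-dien-6-yl]-2,4-dihydroxy-6-methoxyphenyl}methanone | COc1cc(O)c([C@@H](CCC=C(C)C)[C@H](CC=C(C)C)C(C)=C)c(O)c1C(=O)c1ccc2O[Si](C(C)(C)C)(C(C)(C)C)Oc2c1 | intermediate
10 | 9 with a 3-methylbut-2-enyl group at C1 (ring position 5, between OMe and O9–H) | COc1c(CC=C(C)C)c(O)c([C@@H](CCC=C(C)C)[C@H](CC=C(C)C)C(C)=C)c(O)c1C(=O)c1ccc2O[Si](C(C)(C)C)(C(C)(C)C)Oc2c1 | intermediate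
11 | O9-methyl ether of 10 (2-hydroxy-4,6-dimethoxy pattern; O4–H free and chelated) | COc1c(CC=C(C)C)c(OC)c([C@@H](CCC=C(C)C)[C@H](CC=C(C)C)C(C)=C)c(O)c1C(=O)c1ccc2O[Si](C(C)(C)C)(C(C)(C)C)Oc2c1 | intermediate
12 | O4 2-methylprop-2-enyl ether of 11 | COc1c(CC=C(C)C)c(OC)c([C@@H](CCC=C(C)C)[C@H](CC=C(C)C)C(C)=C)c(OCC(C)=C)c1C(=O)c1ccc2O[Si](C(C)(C)C)(C(C)(C)C)Oc2c1 | intermediate
13 | (6R)-2-[(2,2-di-tert-butyl-1,3,2-benzodioxasilol-5-yl)carbonyl]-6-[(6S,7S)-2,10-dimethyl-7-(prop-1-en-2-yl)undeca-2,9-dien-6-yl]-3,5-dimethoxy-4-(3-methylbut-2-enyl)-6-(2-methylprop-2-enyl)cyclohexa-2,4-dien-1-one (ring C6 = core C5) | COC1=C(CC=C(C)C)C(OC)=C(C(=O)c2ccc3O[Si](C(C)(C)C)(C(C)(C)C)Oc3c2)C(=O)[C@]1(CC(C)=C)[C@@H](CCC=C(C)C)[C@H](CC=C(C)C)C(C)=C | intermediate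
14 | (1R,5R,6S,7S)-3-aroyl-2-methoxy-8,8-dimethyl-1,7-bis(3-methylbut-2-enyl)-6-(4-methylpent-3-enyl)-5-(2-methylprop-2-enyl)bicyclo[3.3.1]non-2-ene-4,9-dione (core locants; aroyl = silylene-protected 3,4-dihydroxybenzoyl) | CC(C)=CCC[C@H]1[C@H](CC=C(C)C)C(C)(C)[C@]2(CC=C(C)C)C(OC)=C(C(=O)c3ccc4O[Si](C(C)(C)C)(C(C)(C)C)Oc4c3)C(=O)[C@@]1(CC(C)=C)C2=O | intermediate
15 | (1R,5R,6S,7S,12S)-tricyclic methyl enol ether: 14 with the C11–C12 bond closed (cycloheptane C5–C10–C11–C12–C13–C14–C6 cis-fused at C5–C6, C11 gem-dimethyl, C12 isopropenyl cis to H6) | C=C(C)[C@@H]1CC[C@H]2[C@H](CC=C(C)C)C(C)(C)[C@]3(CC=C(C)C)C(OC)=C(C(=O)c4ccc5O[Si](C(C)(C)C)(C(C)(C)C)Oc5c4)C(=O)[C@@]2(CC1(C)C)C3=O | intermediate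
16 | CNP0140614.2: (1S,5S,6S,7S,12S)-3-(3,4-dihydroxybenzoyl)-4-hydroxy-8,8,11,11-tetramethyl-1,7-bis(3-methylbut-2-enyl)-12-(prop-1-en-2-yl)bicyclo[3.3.1]non-3-ene-2,9-dione with the C10–C14 cycloheptane fused at C5–C6 (core locants, drawn tautomer; C7 prenyl anti to the C9 bridge, C14 syn to it) | C=C(C)[C@@H]1CC[C@H]2[C@H](CC=C(C)C)C(C)(C)[C@]3(CC=C(C)C)C(=O)C(C(=O)c4ccc(O)c(O)c4)=C(O)[C@@]2(CC1(C)C)C3=O | target

## Step count and risks

Total steps: 9. Longest linear sequence: 8 (steps 1, 2, 4, 5, 6, 7, 8, 9; step 3 is a one-step side branch).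

The three steps most likely to fail:

Step 4 (three-component coupling). The ortho-quinone methide 8 can tautomerise to a styrene, lavandulal can epimerise, and the diastereoselectivity at C6 rests on substrate control alone. Fallback: set out from 4 and 6 and condense them with benzenesulfinic acid (CH2Cl2, rt) to the isolable benzylic phenyl sulfone F1, a stable ortho-quinone methide precursor. Then treat F1 at −30 °C in THF with 4-methylpent-3-enylzinc bromide (3 equiv), Cu(OTf)2 (5 mol%) and a chiral phosphoramidite ligand. The organozinc reagent deprotonates the phenols and expels sulfinate to release 8 slowly at low temperature, and the ligand on copper, not the substrate, controls the face of the conjugate addition. The sequence comes back to the route at 9.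

Step 7 (dearomative Claisen). The quaternary centre is very crowded, a Cope shift of the lavandulyl-type 1,5-diene or of the new C5 allyl group can compete at high temperature, and the facial selectivity at C5 rests on a conformational model. Fallback: set out from 11 and form the C5–C bond intermolecularly by a Tsuji–Trost dearomative allylation: methallyl methyl carbonate, [Pd(C3H5)Cl]2 as the source of zerovalent palladium and a DACH-phenyl Trost ligand, THF, rt. C5 is the only carbon ortho to the single phenoxide, O-allylation is reversible under palladium, and the enantiomer of the ligand is chosen to deliver the 2-methylallyl group to the required face. This comes back to the route at 13 and makes no new compound.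

Step 8 (double cationic cyclization). Prenyl groups can be protonated, the carbonyl oxygen O4 can trap either cation, C3 can compete with C1, the last cation can lose a proton to the isopropylidene isomer, and C12 can form as the wrong epimer. Fallback: stop the formic acid treatment at 0 °C once ring B has closed and isolate 14. Then close the seven-membered ring by an electrophilic mercury cyclization: Hg(OTf)2 (divalent mercury, 1.05 equiv), MeNO2, −20 °C, then aq. NaCl. Mercury adds to the terminal carbon of the least hindered 2-methylallyl alkene, the C11 cation is taken by the C6 side-chain alkene and a methyl proton is lost, giving the alkylmercuric chloride F2. Bu3SnH with AIBN in PhMe at 80 °C removes mercury and leaves the C11 methyl group, coming back to the route at 15.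

## Further compounds

F1 | step 4 | benzylic phenyl sulfone: 4 carrying at C5 a (2R)-5-methyl-1-(phenylsulfonyl)-2-(prop-1-en-2-yl)hex-4-enyl group (sulfonyl-carbon epimers) | COc1cc(O)c(C(S(=O)(=O)c2ccccc2)[C@H](CC=C(C)C)C(C)=C)c(O)c1C(=O)c1ccc3O[Si](C(C)(C)C)(C(C)(C)C)Oc3c1
F0 | step 7 | none | none
F2 | step 8 | alkylmercuric chloride: 15 in which one C11 methyl group is a chloromercuriomethyl group (C11 epimers) | C=C(C)[C@@H]1CC[C@H]2[C@H](CC=C(C)C)C(C)(C)[C@]3(CC=C(C)C)C(OC)=C(C(=O)c4ccc5O[Si](C(C)(C)C)(C(C)(C)C)Oc5c4)C(=O)[C@@]2(CC1(C)C[Hg]Cl)C3=O
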